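The earlier runs and the new flask were generated by integration for substances that don't exist; noise was put on by code.

At 30 min, the time of reading, the substrate in these flasks has been warm for different stretches, so first find the concentration that sets the order of its loss.

| flask | substrate | first nucleophile | solid second nucleophile | temperature | remark | time |
|---|---|---|---|---|---|---|
| violet | 20 mM | 18 mM | 40 mM | 10 °C | run made earlier |  |
| teal | 10 mM | 18 mM | 40 mM | 25 °C | run made earlier |  |
| grey | 40 mM | 18 mM | 40 mM | 10 °C | run made earlier |  |
| green | 20 mM | 18 mM | 20 mM | 25 °C | run made earlier |  |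
| Thursday's | 20 mM (fed, over 25 min) | 18.0 mM | 40.0 mM | 25 °C | all else is in the flask from the start; the feed brings no volume worth counting | 30 min |
| Tuesday's | 20 mM (fed, over 25 min) | 18.0 mM | 40.0 mM |  | the addition at −15 °C, then warmed to 25 °C; the feed brings no volume worth counting | 30 min |
| Wednesday's | 20 mM (in portions, 4, over 25 min) | 18.0 mM | 40.0 mM | 25 °C | first portion at the start, last at 25 min | 30 min |
| Sunday's | 20 mM | 18.0 mM | 40.0 mM | 25 °C | everything together at the start | 30 min |

- violet (time / min: target / %, substrate / %): 5.00: 4.0, 95.8; 15.0: 10.9, 85.6; 30.0: 17.9, 75.1; 40.0: 21.0, 68.3; 60.0: 25.1, 57.0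
- teal (time / min: target / %, substrate / %): 6.00: 23.0, 73.0; 12.0: 32.9, 53.9; 20.0: 36.4, 34.9; 25.0: 35.6, 27.2; 30.0: 33.8, 21.3
- grey (time / min: target / %, substrate / %): 12.0: 8.6, 88.6; 25.0: 15.6, 78.7; 40.0: 19.7, 68.0; 50.0: 22.1, 61.3; 60.0: 23.6, 56.1
- green (time / min: target / %, substrate / %): 2.50: 11.0, 87.0; 5.00: 18.8, 76.4; 8.00: 26.0, 65.4; 15.0: 34.2, 45.6; 30.0: 31.3, 22.8

(standard deviation of a reading: 0.3 percentage points)

- at the start none of the solid second nucleophile is in solution

1. which flask leads in amount of target, in percent of the substrate charged ("all alike" within 1.5 percentage points) (Thursday's / Tuesday's / Wednesday's / Sunday's / all alike)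
2. how much target is there at the end, in percent of the substrate charged: Thursday's
3. how much target is there at the end, in percent of the substrate charged: Tuesday's
4. how much target is there at the end, in percent of the substrate charged: Wednesday's
5. how much target is there at the end, in percent of the substrate charged: Sunday's

It is the substrate's own. The grey run has twice the charge of the violet run, yet at 60.0 min they read 56.1% and 57.0%: first order. The first nucleophile stood at 18 mM in each earlier run, so its order cannot be read here. In the teal run the substrate reads 73.0% at 6.00 min and 21.3% at 30.0 min, which gives 0.0513 min⁻¹. Call this k, the share of the standing substrate lost per minute at 25 °C, the substrate clock.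

The bench rule treats a fed charge as a batch charged at mid-feed, which leaves 40.7% in Thursday's flask. But that rule needs k times the feed time well below one, and here it is 1.28. So average the clock over the ages instead: by this reckoning Thursday's keeps 43.6% of its substrate, Wednesday's 45.5%, Sunday's 21.4%.

For Tuesday's, the violet run gives 0.00944 min⁻¹ at 10 °C. Stretched on a log scale to −15 °C, that becomes 5.62 × 10⁻⁴ min⁻¹, so by this estimate hardly any of Tuesday's substrate goes during the feed, and the warm stretch leaves 77.4%.

By the clock, Thursday's flask holds twice the unreacted substrate of Sunday's. Yet the teal target reads 36.4% at 20.0 min and 33.8% at 30.0 min, so target is lost as well, and the substrate clock does not weigh that loss against the substrate kept.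

The forecast puts 32.5% on Thursday's, 19% on Tuesday's, 30.5% on Wednesday's and 32% on Sunday's, saying “Thursday only narrowly leads Sunday”.

The flasks give 29.2%, 16.1%, 27.4% and 31.1% in that order, so Sunday's leads.

    substrate ⇌ intermediate (K = 0.0240, k = 0.0610 min⁻¹, Ea = 87.0 kJ mol⁻¹, ΔH = −72.0 kJ mol⁻¹)
    first nucleophile + intermediate → target (k = 900 M⁻¹ min⁻¹, Ea = 52.0 kJ mol⁻¹)
    second nucleophile + intermediate → other capture product (k = 880 M⁻¹ min⁻¹, Ea = 47.0 kJ mol⁻¹)
    solid second nucleophile ⇌ second nucleophile, rate k4*(cs4 - [second nucleophile]) while solid is left; crystals form when [second nucleophile] > cs4 (solubility = 14.0 mM, k = 0.0180 min⁻¹)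
    target ⇌ isomer of the product (K = 9.70, k = 0.0400 min⁻¹, Ea = 85.0 kJ mol⁻¹, ΔH = −28.0 kJ mol⁻¹)
    substrate + intermediate → side product (k = 16.0 M⁻¹ min⁻¹, Ea = 52.0 kJ mol⁻¹)
    (constants at 25 °C)

In Sunday's flask the substrate's step to the intermediate, forward rate alone, has a half-life of 11 min, shorter than the 17 min of the target's step to the isomer of the product, also forward rate alone. At 30.0 min Thursday's flask holds 21 percentage points more substrate than Sunday's and 16 points less isomer of the product.

Now take Tuesday's flask read at 2.0 h: the clock, run from the end of the feed, leaves 0.763% of the substrate. The computed flask holds 0.788%, with the target down to 8.52%.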